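**Retrosynthetic overview**
- Side chain last: the C5–C1′ bond comes from Felkin–Anh addition of the ring-A aryllithium (from the 5-bromide) to O-TBS-(R)-lactaldehyde; C2′ comes from the chiral pool, C1′ from the addition.
- Ring C (the dihydrofuran, the only ring that is built) comes from reduction of an (S)-α-aryl ketone and acid-mediated closure of the O–C2 bond, trans under thermodynamic control.
- Key disconnection C3–C3a: nickel-catalysed enantioconvergent radical arylation of racemic 2-bromo-1-(3,4-dimethoxyphenyl)propan-1-one with a ring-A arylzinc (planar α-keto radical); this sets C3.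
- The bromoketone comes from veratrole and 2-bromopropanoyl bromide (Friedel–Crafts); the ring-A iodide comes from guaiacol (Br para, I ortho, MOM ether).
- Rings A and B are both bought as catechol; ring C is formed in step 7.

Assumption: (2R)-2-[(tert-butyldimethylsilyl)oxy]propanal (from D-lactate) is bought as a catalogue compound.
Assumption: the nickel/pybox catalyst induces in the same sense as in the published aryl alkyl ketone cases; the ligand enantiomer written is the one that gives the (S)-ketone, and its mirror image is used if the first run shows the opposite.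

**Step 1**
Reactants: 1 benzene-1,2-diol (catechol)
Product: 2 1,2-dimethoxybenzene (veratrole)
Conditions: MeI (2.5 equiv), K2CO3 (3 equiv), acetone, reflux
Reagents that add atoms: iodomethane, CI
Why: Double Williamson O-methylation of both phenol groups; no stereocentre is involved.

**Step 2**
Reactants: 2 1,2-dimethoxybenzene; 3 2-bromopropanoyl bromide (racemic)
Product: 4 rac-2-bromo-1-(3,4-dimethoxyphenyl)propan-1-one
Conditions: AlCl3 (1.2 equiv), CH2Cl2, 0 °C to rt
Reagents that add atoms: none
Why: Friedel–Crafts acylation goes para to one methoxy group (position 4 of veratrole) and installs the whole C2/C3/methyl unit of ring C in one operation; the bromide may be racemic because step 6 is stereoconvergent.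

**Step 3**
Reactants: 1 benzene-1,2-diol (catechol)
Product: 5 2-methoxyphenol (guaiacol)
Conditions: MeI (1.0 equiv), K2CO3 (1.0 equiv), acetone, reflux; fractional distillation
Reagents that add atoms: iodomethane, CI
Why: Williamson mono-methylation of the catechol mono-anion; unreacted catechol and some veratrole are removed by distillation.

**Step 4**
Reactants: 5 2-methoxyphenol
Product: 7 4-bromo-2-iodo-6-methoxyphenol, via 4-bromo-2-methoxyphenol 6 (not isolated)
Conditions: NBS (1.0 equiv), MeCN, 0 °C; then NIS (1.05 equiv), TsOH·H2O (10 mol %), rt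
Reagents that add atoms: N-bromosuccinimide, O=C1CCC(=O)N1Br; N-iodosuccinimide, O=C1CCC(=O)N1I
Why: Electrophilic aromatic halogenation directed by the free OH: bromine goes para, then iodine takes the only remaining ortho position, giving the future C5 handle and the future C3a handle.

**Step 5**
Reactants: 7 4-bromo-2-iodo-6-methoxyphenol
Product: 8 5-bromo-1-iodo-3-methoxy-2-(methoxymethoxy)benzene
Conditions: NaH, THF, 0 °C; MOMCl, 0 °C to rt
Reagents that add atoms: chloromethyl methyl ether, COCCl
Why: Williamson-type MOM protection masks the phenol for the organometallic steps, and the MOM group is removed by the acid that closes ring C in step 7.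

**Step 6**
Reactants: 8 5-bromo-1-iodo-3-methoxy-2-(methoxymethoxy)benzene; 4 rac-2-bromo-1-(3,4-dimethoxyphenyl)propan-1-one
Product: 11 (2S)-2-[5-bromo-3-methoxy-2-(methoxymethoxy)phenyl]-1-(3,4-dimethoxyphenyl)propan-1-one, via arylmagnesium chloride 9 (not isolated), via arylzinc iodide 10 (not isolated)
Conditions: 8, i-PrMgCl·LiCl, THF, −20 °C; ZnI2, 0 °C, volatiles (with 2-iodopropane) removed, residue in glyme; then 4 (0.75 equiv), NiCl2·glyme (5 mol %), (R,R)-Ph-pybox-type ligand (6.5 mol %), glyme/THF, −30 °C
Reagents that add atoms: none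
Why: Knochel iodine–magnesium exchange touches only the C–I bond and transmetalation gives the arylzinc iodide; in the nickel-catalysed enantioconvergent Negishi arylation (Fu type) monovalent nickel abstracts bromine from 4 to give a planar α-keto carbon radical, which is captured by the chiral aryl-nickel species and released by reductive elimination from trivalent nickel, so the C3–C3a bond forms in a radical step and both enantiomers of 4 converge on the (S)-ketone (C3 of the target) under ligand control; the ortho-alkoxy arylzinc lies at the edge of the reported scope and is the calculated risk of the route.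

**Step 7**
Reactants: 11 (2S)-2-[5-bromo-3-methoxy-2-(methoxymethoxy)phenyl]-1-(3,4-dimethoxyphenyl)propan-1-one
Product: 13 (2S,3S)-5-bromo-2-(3,4-dimethoxyphenyl)-7-methoxy-3-methyl-2,3-dihydro-1-benzofuran, via benzylic alcohol 12 (not isolated)
Conditions: NaBH4, CeCl3·7H2O, MeOH/THF, −40 °C; then HCl (1.25 M in MeOH), 0 °C to rt
Reagents that add atoms: none
Why: Luche-type reduction is fast and non-basic, so C3 is not epimerised (the carbinol configuration does not matter); HCl/MeOH then removes the MOM group and ionises the electron-rich benzylic alcohol, the phenol oxygen closes ring C by SN1 intramolecular etherification, and reversible ionisation at C2 funnels any cis isomer to the thermodynamically favoured 2,3-trans product, which is (2S) from the fixed (3S) centre.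

**Step 8**
Reactants: 13 (2S,3S)-5-bromo-2-(3,4-dimethoxyphenyl)-7-methoxy-3-methyl-2,3-dihydro-1-benzofuran; 14 (2R)-2-[(tert-butyldimethylsilyl)oxy]propanal
Product: 17 (1S,2R)-1-[(2S,3S)-2-(3,4-dimethoxyphenyl)-7-methoxy-3-methyl-2,3-dihydro-1-benzofuran-5-yl]propane-1,2-diol, via aryllithium 15 (not isolated), via mono-TBS ether 16 (not isolated)
Conditions: n-BuLi, THF, −78 °C; 14, −78 °C; AcOH; then TBAF, THF, 0 °C to rt
Reagents that add atoms: none
Why: Bromine–lithium exchange followed by polar Felkin–Anh addition to the non-chelating α-silyloxy aldehyde (nucleophile anti to the C–O bond) gives the anti (erythro) adduct, so C1′ is set (S) relative to the pool-derived (R) C2′ (expected d.r. about 4–5:1, the syn isomer is removed at the diol stage), and fluoride desilylation in the same pot gives the target.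

**Compound list**
1 | benzene-1,2-diol (catechol) | Oc1ccccc1O | starting material
2 | 1,2-dimethoxybenzene (veratrole) | COc1ccccc1OC | intermediate
3 | 2-bromopropanoyl bromide (racemic) | CC(Br)C(Br)=O | starting material
4 | rac-2-bromo-1-(3,4-dimethoxyphenyl)propan-1-one | COc1ccc(cc1OC)C(=O)C(C)Br | intermediate
5 | 2-methoxyphenol (guaiacol) | COc1ccccc1O | intermediate
6 | 4-bromo-2-methoxyphenol | COc1cc(Br)ccc1O | intermediate
7 | 4-bromo-2-iodo-6-methoxyphenol | COc1cc(Br)cc(I)c1O | intermediate
8 | 5-bromo-1-iodo-3-methoxy-2-(methoxymethoxy)benzene | COCOc1c(I)cc(Br)cc1OC | intermediate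
9 | [5-bromo-3-methoxy-2-(methoxymethoxy)phenyl]magnesium chloride | COCOc1c([Mg]Cl)cc(Br)cc1OC | intermediate
10 | [5-bromo-3-methoxy-2-(methoxymethoxy)phenyl]zinc iodide | COCOc1c([Zn]I)cc(Br)cc1OC | intermediate
11 | (2S)-2-[5-bromo-3-methoxy-2-(methoxymethoxy)phenyl]-1-(3,4-dimethoxyphenyl)propan-1-one | COc1ccc(cc1OC)C(=O)[C@@H](C)c1cc(Br)cc(OC)c1OCOC | intermediate
12 | (2S)-2-[5-bromo-3-methoxy-2-(methoxymethoxy)phenyl]-1-(3,4-dimethoxyphenyl)propan-1-ol (both C1 epimers) | COc1ccc(cc1OC)C(O)[C@@H](C)c1cc(Br)cc(OC)c1OCOC | intermediate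
13 | (2S,3S)-5-bromo-2-(3,4-dimethoxyphenyl)-7-methoxy-3-methyl-2,3-dihydro-1-benzofuran | COc1ccc([C@H]2Oc3c(OC)cc(Br)cc3[C@@H]2C)cc1OC | intermediate
14 | (2R)-2-[(tert-butyldimethylsilyl)oxy]propanal | C[C@@H](O[Si](C)(C)C(C)(C)C)C=O | starting material
15 | [(2S,3S)-2-(3,4-dimethoxyphenyl)-7-methoxy-3-methyl-2,3-dihydro-1-benzofuran-5-yl]lithium | COc1ccc([C@H]2Oc3c(OC)cc([Li])cc3[C@@H]2C)cc1OC | intermediate
16 | (1S,2R)-2-[(tert-butyldimethylsilyl)oxy]-1-[(2S,3S)-2-(3,4-dimethoxyphenyl)-7-methoxy-3-methyl-2,3-dihydro-1-benzofuran-5-yl]propan-1-ol | COc1ccc([C@H]2Oc3c(OC)cc([C@H](O)[C@@H](C)O[Si](C)(C)C(C)(C)C)cc3[C@@H]2C)cc1OC | intermediate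
17 | (1S,2R)-1-[(2S,3S)-2-(3,4-dimethoxyphenyl)-7-methoxy-3-methyl-2,3-dihydro-1-benzofuran-5-yl]propane-1,2-diol | COc1ccc([C@H]2Oc3c(OC)cc([C@H](O)[C@@H](C)O)cc3[C@@H]2C)cc1OC | target

**Totals**
Total step count: 8. Longest linear sequence: 6 steps (steps 3, 4, 5, 6, 7, 8).

**Three steps most likely to fail**

Step 6. The ortho-alkoxy arylzinc may transmetalate slowly or give low ee. The fallback sets out from 2 and 7 and comes back at 13; it makes the same C3–C3a bond by an aryl radical cyclisation after C2 has been set. NBS in MeCN converts 2 into 4-bromo-1,2-dimethoxybenzene F1. Suzuki–Miyaura coupling with potassium vinyltrifluoroborate (PdCl2(dppf), Et3N, n-PrOH, 90 °C) gives 4-ethenyl-1,2-dimethoxybenzene F2. Cross-metathesis with allyl methyl carbonate (second-generation Hoveyda–Grubbs catalyst, CH2Cl2, 40 °C) gives (E)-3-(3,4-dimethoxyphenyl)prop-2-en-1-yl methyl carbonate F3. Iridium-catalysed branched-selective allylic etherification of F3 with the sodium salt of 7 ([Ir(cod)Cl]2, Feringa-type phosphoramidite of the enantiomeric series that gives the (S)-ether, THF, 50 °C) gives 5-bromo-2-{[(1S)-1-(3,4-dimethoxyphenyl)prop-2-en-1-yl]oxy}-1-iodo-3-methoxybenzene F4. Bu3SnH/Et3B/air (toluene, 0 °C) then abstracts iodine only; the aryl radical closes 5-exo-trig onto the vinyl group anti to the C2 aryl group, and hydrogen transfer to the CH2 radical gives 13.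

Step 7. C3 may erode during hydride reduction of the enolisable α-aryl ketone, or the one-pot acid stage may be unclean. The fallback sets out from 11 and comes back at 12; it secures C3 by dynamic kinetic resolution instead of relying on configurational stability. Transfer hydrogenation with RuCl(p-cymene)[(S,S)-TsDPEN] (or its mirror image, whichever is Felkin-matched with the (2S) ketone), HCO2H and DBU in DMF at 40 °C racemises the α-aryl centre through the enol while only one enantiomer is reduced. This gives 12 as essentially one isomer whatever the ee of 11. The ring closure is then run as a separate operation with TsOH in MeOH, which traps the MOM-derived formaldehyde as its acetal. No compound outside the list is made (F0).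

Step 8. The Felkin–Anh selectivity of the aryllithium addition may be low. The fallback sets out from 13 and 14 and comes back at 17; C1′ is set by chelation-controlled ketone reduction instead. The same addition is worked up before desilylation to give 16 together with its C1′ epimer, (1R,2R)-2-[(tert-butyldimethylsilyl)oxy]-1-[(2S,3S)-2-(3,4-dimethoxyphenyl)-7-methoxy-3-methyl-2,3-dihydro-1-benzofuran-5-yl]propan-1-ol F5. Dess–Martin periodinane (NaHCO3, CH2Cl2) converges both epimers on (2R)-2-[(tert-butyldimethylsilyl)oxy]-1-[(2S,3S)-2-(3,4-dimethoxyphenyl)-7-methoxy-3-methyl-2,3-dihydro-1-benzofuran-5-yl]propan-1-one F6. HF·pyridine (THF, 0 °C) gives (2R)-1-[(2S,3S)-2-(3,4-dimethoxyphenyl)-7-methoxy-3-methyl-2,3-dihydro-1-benzofuran-5-yl]-2-hydroxypropan-1-one F7. Zn(BH4)2 (Et2O, −20 °C) reduces F7 through the five-membered zinc chelate from the face of the α-hydrogen and gives the anti diol 17.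

**Further compounds**
F1 | step 6 | 4-bromo-1,2-dimethoxybenzene | COc1ccc(Br)cc1OC
F2 | step 6 | 4-ethenyl-1,2-dimethoxybenzene | COc1ccc(C=C)cc1OC
F3 | step 6 | (E)-3-(3,4-dimethoxyphenyl)prop-2-en-1-yl methyl carbonate | COC(=O)OC/C=C/c1ccc(OC)c(OC)c1
F4 | step 6 | 5-bromo-2-{[(1S)-1-(3,4-dimethoxyphenyl)prop-2-en-1-yl]oxy}-1-iodo-3-methoxybenzene | COc1ccc([C@H](C=C)Oc2c(OC)cc(Br)cc2I)cc1OC
F0 | step 7 | none | none
F5 | step 8 | (1R,2R)-2-[(tert-butyldimethylsilyl)oxy]-1-[(2S,3S)-2-(3,4-dimethoxyphenyl)-7-methoxy-3-methyl-2,3-dihydro-1-benzofuran-5-yl]propan-1-ol | COc1ccc([C@H]2Oc3c(OC)cc([C@@H](O)[C@@H](C)O[Si](C)(C)C(C)(C)C)cc3[C@@H]2C)cc1OC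
F6 | step 8 | (2R)-2-[(tert-butyldimethylsilyl)oxy]-1-[(2S,3S)-2-(3,4-dimethoxyphenyl)-7-methoxy-3-methyl-2,3-dihydro-1-benzofuran-5-yl]propan-1-one | COc1ccc([C@H]2Oc3c(OC)cc(C(=O)[C@@H](C)O[Si](C)(C)C(C)(C)C)cc3[C@@H]2C)cc1OC
F7 | step 8 | (2R)-1-[(2S,3S)-2-(3,4-dimethoxyphenyl)-7-methoxy-3-methyl-2,3-dihydro-1-benzofuran-5-yl]-2-hydroxypropan-1-one | COc1ccc([C@H]2Oc3c(OC)cc(C(=O)[C@@H](C)O)cc3[C@@H]2C)cc1OC
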